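**Strategy**

Everything rests on one disconnection: the cyclobutane (C4–C5–C6–C7) is read as a contracted cyclopentanone. The feature exploited is that quaternary, methyl-bearing C7 lies next to C6, whose isopropenyl group is attached through a single carbon outside the ring; putting that carbon back into the four-membered ring gives a 2,2,3-trisubstituted cyclopentanone. The key step, a photochemical Wolff rearrangement of the derived 2-diazo ketone, shifts C7 from the carbonyl carbon to C6: it forms the C6–C7 bond, closes the cyclobutane with the trans C4/C7 fusion intact and expels the carbonyl carbon as an ester. Its precursor is a ketal-protected, cyclopentanone-fused cyclodecene built from (R)-carvone and 2-methylcyclopent-2-enone by enolate alkylation and ring-closing metathesis.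

Key step: step 18

**Remarks**

- Numbering of the target: C1 is the ring carbon bearing the exo-methylene group; C2 and C3 follow; C4 is the ring-fusion CH; C5 (CH2) and C6 (CH-isopropenyl) complete the cyclobutane with quaternary C7; C8, C9, C10 (acrylic acid branch), C11 and C12 (prenyl branch) lead back to C1.
- Assumption: the C6 epimer with the ester (later acetyl) group cis to the C7 methyl group, i.e. trans to the C8 branch and 1,3-cis to the C3 branch, is taken to be the more stable one.
- The ring alkene made in step 15 is drawn Z; either geometry serves because it is reduced in step 20.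

**Route**

Step 1
Reactants: 1 (R)-(−)-carvone
Product: 2 (R)-10-chlorocarvone
Conditions: Ca(OCl)2, CO2 (dry ice), CH2Cl2/H2O, 0 °C
Reagents that add atoms: calcium hypochlorite ([Ca+2].[O-]Cl.[O-]Cl)
Why: Ene-type allylic chlorination by hypochlorous acid attacks the electron-rich 1,1-disubstituted alkene and not the conjugated one, and the stereocentre is not involved.

Step 2
Reactants: 2 (R)-10-chlorocarvone
Product: 4 (R)-10-hydroxycarvone, via 10-acetoxycarvone 3 (not isolated)
Conditions: KOAc, NaI (cat.), DMF, 60 °C; then K2CO3, MeOH, 0 °C → rt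
Reagents that add atoms: potassium acetate (CC(=O)[O-].[K+])
Why: SN2 displacement of the primary allylic chloride by acetate and base-catalysed transesterification free the alcohol under conditions too mild to epimerise or aromatise the enone.

Step 3
Reactants: 4 (R)-10-hydroxycarvone
Product: 5 (R)-10-(tert-butyldiphenylsilyloxy)carvone
Conditions: TBDPSCl, imidazole, DMF, rt
Reagents that add atoms: tert-butylchlorodiphenylsilane (CC(C)(C)[Si](Cl)(c1ccccc1)c1ccccc1)
Why: Standard silylation of a primary alcohol, the bulky TBDPS ether being chosen because it survives all later steps and shields the neighbouring 1,1-disubstituted alkene from peracid and metathesis catalysts.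

Step 4
Reactants: 5 (R)-10-(tert-butyldiphenylsilyloxy)carvone
Product: 6 trans-3-allyl silyl enol ether
Conditions: CuBr·SMe2, allylMgBr, THF, −78 °C; TMSCl, then 5; Et3N quench
Reagents that add atoms: allylmagnesium bromide (C=CC[Mg]Br); chlorotrimethylsilane (C[Si](C)(C)Cl)
Why: TMSCl-accelerated conjugate addition of allylcopper delivers the allyl group axially, anti to the C5 substituent (new centre C12, trans-3,5), and traps the enolate regiospecifically as the tetrasubstituted silyl enol ether.

Step 5
Reactants: 6 trans-3-allyl silyl enol ether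
Product: 8 α-hydroxy ketone, via silyloxy ketone 7 (not isolated)
Conditions: mCPBA, NaHCO3, CH2Cl2, −20 °C; then PPTS, MeOH, rt
Reagents that add atoms: 3-chloroperoxybenzoic acid (OOC(=O)c1cccc(Cl)c1)
Why: Rubottom oxidation, in which the silyl enol ether is by far the most electron-rich alkene and is the only one epoxidised; the new carbinol centre is irrelevant because step 6 destroys it.

Step 6
Reactants: 8 α-hydroxy ketone
Product: 9 allyl keto ester
Conditions: Pb(OAc)4, MeOH/benzene, 0 °C
Reagents that add atoms: methanol (CO)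
Why: Criegee-type cleavage of the α-ketol through its methanol hemiketal cuts the old carvone C1–C2 bond, giving the methyl ester (future C8) and the methyl ketone (future C1 and C2) without touching C10 or C12.

Step 7
Reactants: 9 allyl keto ester
Product: 10 prenyl keto ester
Conditions: 2-methyl-2-butene (excess), second-generation Hoveyda–Grubbs catalyst (5 mol %), CH2Cl2, 40 °C
Reagents that add atoms: 2-methyl-2-butene (CC=C(C)C)
Why: Olefin cross-metathesis converts the monosubstituted allyl terminus into the prenyl group, while the hindered 1,1-disubstituted alkene does not react.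

Step 8
Reactants: 10 prenyl keto ester
Product: 14 vinyl ketone ester, via lithium enolate 11 (not isolated), via Mannich base 12 (not isolated), via ammonium iodide 13 (not isolated)
Conditions: LDA, THF, −78 °C; Me2N=CH2+ I− (Eschenmoser's salt), −78 → 0 °C; then MeI, CH2Cl2, rt; then aq. NaHCO3, rt
Reagents that add atoms: N,N-dimethylmethyleneiminium iodide (C=[N+](C)C.[I-])
Why: Kinetic deprotonation takes the methyl group of the ketone (more acidic than the ester, less hindered than C12–H), and Mannich reaction, quaternisation and Hofmann-type elimination then give the vinyl ketone without enolising C12.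

Step 9
Reactants: 14 vinyl ketone ester
Product: 15 vinyl dioxolane ester
Conditions: (TMSOCH2)2, TMSOTf (cat.), CH2Cl2, −78 °C; pyridine quench
Reagents that add atoms: 1,2-bis(trimethylsilyloxy)ethane (C[Si](C)(C)OCCO[Si](C)(C)C)
Why: Aprotic silyl-triflate-catalysed ketalisation (Noyori conditions) converts the enone carbonyl into the dioxolane at low temperature without conjugate addition of the diol and without epimerising C12.

Step 10
Reactants: 15 vinyl dioxolane ester
Product: 16 primary alcohol
Conditions: LiAlH4, Et2O, 0 °C; aq. NaOH work-up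
Reagents that add atoms: none
Why: Hydride reduction of the ester to the primary alcohol, with ketal, silyl ether and alkenes inert.

Step 11
Reactants: 16 primary alcohol
Product: 17 chain iodide
Conditions: PPh3, I2, imidazole, CH2Cl2, 0 °C → rt
Reagents that add atoms: iodine ([I][I])
Why: Appel-type iodination replaces the primary hydroxyl by iodide in an SN2 step under imidazole-buffered conditions that spare the ketal.

Step 12
Reactants: 18 2-methylcyclopent-2-en-1-one
Product: 20 (S)-silyl enol ether, via magnesium enolate 19 (not isolated)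
Conditions: vinylMgBr, CuBr·SMe2 (5 mol %), Josiphos-type ferrocenyl diphosphine (6 mol %), t-BuOMe, −78 °C; then TMSCl, Et3N, HMPA, −78 → 0 °C
Reagents that add atoms: vinylmagnesium bromide (C=C[Mg]Br); chlorotrimethylsilane (C[Si](C)(C)Cl)
Why: Copper-catalysed asymmetric conjugate addition of a Grignard reagent to a 2-substituted cyclopentenone, in which the ligand enantiomer (chosen and checked on 20) fixes the face of vinyl delivery and so the (S) centre (C4), the enolate being stored regiospecifically as its silyl ether.

Step 13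
Reactants: 20 (S)-silyl enol ether; 17 chain iodide
Product: 22 alkylated cyclopentanone (open diene), via lithium enolate 21 (not isolated)
Conditions: 20 (2 equiv), MeLi, THF, 0 °C → rt; then 17, HMPA, −78 → −20 °C
Reagents that add atoms: none
Why: The lithium enolate released regiospecifically from the silyl enol ether is alkylated (SN2) by the primary iodide on the face opposite the adjacent vinyl group, which sets quaternary C7 with the chain trans to vinyl.

Step 14
Reactants: 22 alkylated cyclopentanone (open diene)
Product: 23 prenyl epoxide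
Conditions: mCPBA (1.05 equiv), NaHCO3, CH2Cl2, −20 → 0 °C
Reagents that add atoms: 3-chloroperoxybenzoic acid (OOC(=O)c1cccc(Cl)c1)
Why: Prilezhaev epoxidation picks the trisubstituted prenyl alkene (the most electron-rich one) and so masks the alkene that would otherwise close a cyclopentene with the neighbouring vinyl ketal in step 15; the epoxide CH centre forms as a mixture and is removed in step 16.

Step 15
Reactants: 23 prenyl epoxide
Product: 24 ring-closed epoxide
Conditions: second-generation Hoveyda–Grubbs catalyst (10 mol %), toluene (0.001 M), 80 °C, argon sparge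
Reagents that add atoms: none
Why: Ring-closing metathesis of the two monosubstituted vinyl groups forms C2=C3 and the ten-membered ring at high dilution, helped by the trans arrangement of the two arms on the cyclopentanone.

Step 16
Reactants: 24 ring-closed epoxide
Product: 25 bicyclic ketone with prenyl group restored
Conditions: WCl6, n-BuLi (2 equiv per W), THF, −78 °C → rt; then 24, rt
Reagents that add atoms: none
Why: Deoxygenation of the epoxide by lower-valent tungsten chloride removes the oxygen and returns the prenyl alkene, a reaction type that tolerates ketones, esters and ethers at room temperature.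

Step 17
Reactants: 25 bicyclic ketone with prenyl group restored
Product: 28 2-diazo ketone, via lithium enolate 26 (not isolated), via trifluoroacetyl ketone 27 (not isolated)
Conditions: LiHMDS, THF, −78 °C; CF3CO2CH2CF3; AcOH quench; then MsN3, Et3N, H2O (1 equiv), MeCN, rt
Reagents that add atoms: methanesulfonyl azide (CS(=O)(=O)N=[N+]=[N-])
Why: Deacylative Regitz diazo transfer: quaternary C7 leaves C6 as the only enolisable position, so trifluoroacetylation and diazo transfer with loss of the trifluoroacetyl group place the diazo group on C6 alone.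

Step 18
Reactants: 28 2-diazo ketone
Product: 31 trans-fused cyclobutane methyl ester, via ketene 29 (not isolated), via C6-epimeric ester 30 (not isolated)
Conditions: hν (medium-pressure Hg lamp, Pyrex, λ > 300 nm), MeOH, 0–20 °C; then NaOMe, MeOH, 40 °C
Reagents that add atoms: methanol (CO)
Why: Light expels N2 from the cyclic diazo ketone, which is locked s-cis, with a concerted 1,2-shift of C7 from the carbonyl carbon to C6; the resulting ketene, exocyclic to the new four-membered ring, is captured by methanol and the ester enol tautomerises. The closest known reaction type is the photochemical Wolff ring contraction of 2-diazocyclopentanones, in particular of 16-diazo-17-keto steroids to trans-fused D-nor (cyclobutane) esters beside an angular methyl group. The cyclobutane C4–C5–C6–C7 is closed by a 1,2-alkyl shift (five-to-four ring contraction), not by a cyclisation, so no strained ring has to be formed by bringing two ends together. C7 migrates with retention and C4 is untouched, so the trans fusion is inherited from the trans-2,3-disubstituted cyclopentanone; the new centre C6 is set by protonation of the ester enol from the less hindered face and then by methoxide equilibration towards the isomer with the ester cis to the C7 methyl group. The step needs regioselective migration, secured because C7 is the only carbon on the non-diazo side of the carbonyl, and rearrangement in preference to O–H insertion, favoured by the fixed s-cis geometry. It also needs chemoselectivity, secured by the ketal on C1 and the absence of any other chromophore above 300 nm.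

Step 19
Reactants: 31 trans-fused cyclobutane methyl ester
Product: 33 enone methyl ketone, via methyl enol ether 32 (not isolated)
Conditions: Cp2TiMe2 (3 equiv), toluene, 70 °C, dark; then 1 M HCl, THF, 0 °C → rt
Reagents that add atoms: dimethyltitanocene (C[Ti](C)(C1C=CC=C1)C1C=CC=C1); water (O)
Why: Petasis methylenation turns the ester into its methyl enol ether, and mild aqueous acid then hydrolyses both the enol ether (to the C6 acetyl group) and the allylic dioxolane (to the C1 enone), with C6 keeping or regaining its preferred configuration.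

Step 20
Reactants: 33 enone methyl ketone
Product: 34 diketone
Conditions: [(Ph3P)CuH]6 (0.4 equiv), benzene, H2O (5 equiv), rt
Reagents that add atoms: none
Why: Conjugate reduction by the phosphine copper hydride (Stryker's reagent) saturates C2=C3 of the enone only, leaving the acetyl ketone and all isolated alkenes untouched.

Step 21
Reactants: 34 diketone
Product: 35 bis-methylene silyl ether
Conditions: Cp2TiMe2 (6 equiv), toluene, 70 °C, dark
Reagents that add atoms: dimethyltitanocene (C[Ti](C)(C1C=CC=C1)C1C=CC=C1)
Why: Petasis methylenation with the non-basic titanium methylidene converts both ketones into exo-methylene groups without epimerising the adjacent centres C6 and C12.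

Step 22
Reactants: 35 bis-methylene silyl ether
Product: 36 allylic alcohol
Conditions: TBAF, THF, 0 °C → rt
Reagents that add atoms: none
Why: Fluoride-induced cleavage of the silyl ether, nothing else in the tetraene being fluoride-sensitive.

Step 23
Reactants: 36 allylic alcohol
Product: 37 enal
Conditions: MnO2 (activated, excess), CH2Cl2, rt
Reagents that add atoms: none
Why: MnO2 oxidises the allylic alcohol selectively to the 2-substituted acrolein.

Step 24
Reactants: 37 enal
Product: 38 CNP0198062.1
Conditions: NaClO2, NaH2PO4, 2-methyl-2-butene, t-BuOH/H2O, 0 °C → rt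
Reagents that add atoms: sodium chlorite ([Na+].[O-]Cl=O)
Why: Pinnick oxidation converts the enal into the acrylic acid, with 2-methyl-2-butene scavenging hypochlorous acid so that the alkenes are not chlorinated.

**Compound list**

1 | (R)-(−)-carvone, (R)-2-methyl-5-(prop-1-en-2-yl)cyclohex-2-en-1-one | CC1=CC[C@H](CC1=O)C(=C)C | starting material
2 | (R)-5-(3-chloroprop-1-en-2-yl)-2-methylcyclohex-2-en-1-one (10-chlorocarvone) | CC1=CC[C@H](CC1=O)C(=C)CCl | intermediate
3 | (R)-2-(4-methyl-5-oxocyclohex-3-en-1-yl)allyl acetate (10-acetoxycarvone; not isolated) | CC1=CC[C@H](CC1=O)C(=C)COC(C)=O | intermediate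
4 | (R)-5-(3-hydroxyprop-1-en-2-yl)-2-methylcyclohex-2-en-1-one (10-hydroxycarvone) | CC1=CC[C@H](CC1=O)C(=C)CO | intermediate
5 | (R)-5-[3-(tert-butyldiphenylsilyloxy)prop-1-en-2-yl]-2-methylcyclohex-2-en-1-one | CC1=CC[C@H](CC1=O)C(=C)CO[Si](c1ccccc1)(c1ccccc1)C(C)(C)C | intermediate
6 | (3R,5R)-3-allyl-2-methyl-5-[3-(TBDPS-oxy)prop-1-en-2-yl]-1-(trimethylsilyloxy)cyclohex-1-ene, allyl trans to the C5 group | CC1=C(O[Si](C)(C)C)C[C@H](C(=C)CO[Si](c2ccccc2)(c2ccccc2)C(C)(C)C)C[C@H]1CC=C | intermediate
7 | (3R,5R)-3-allyl-2-methyl-2-(trimethylsilyloxy)-5-[3-(TBDPS-oxy)prop-1-en-2-yl]cyclohexan-1-one, C2 epimers (not isolated) | CC1(O[Si](C)(C)C)C(=O)C[C@H](C(=C)CO[Si](c2ccccc2)(c2ccccc2)C(C)(C)C)C[C@H]1CC=C | intermediate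
8 | (3R,5R)-3-allyl-2-hydroxy-2-methyl-5-[3-(TBDPS-oxy)prop-1-en-2-yl]cyclohexan-1-one, C2 epimers | CC1(O)C(=O)C[C@H](C(=C)CO[Si](c2ccccc2)(c2ccccc2)C(C)(C)C)C[C@H]1CC=C | intermediate
9 | methyl (3R,5R)-5-acetyl-3-[3-(TBDPS-oxy)prop-1-en-2-yl]oct-7-enoate | COC(=O)C[C@H](C(=C)CO[Si](c1ccccc1)(c1ccccc1)C(C)(C)C)C[C@H](C(C)=O)CC=C | intermediate
10 | methyl (3R,5R)-5-acetyl-8-methyl-3-[3-(TBDPS-oxy)prop-1-en-2-yl]non-7-enoate | COC(=O)C[C@H](C(=C)CO[Si](c1ccccc1)(c1ccccc1)C(C)(C)C)C[C@H](C(C)=O)CC=C(C)C | intermediate
11 | lithium enolate of 10 at the acetyl methyl group (not isolated) | [Li+].COC(=O)C[C@H](C(=C)CO[Si](c1ccccc1)(c1ccccc1)C(C)(C)C)C[C@H](C([O-])=C)CC=C(C)C | intermediate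
12 | methyl (3R,5R)-5-[3-(dimethylamino)propanoyl]-8-methyl-3-[3-(TBDPS-oxy)prop-1-en-2-yl]non-7-enoate (not isolated) | COC(=O)C[C@H](C(=C)CO[Si](c1ccccc1)(c1ccccc1)C(C)(C)C)C[C@H](C(=O)CCN(C)C)CC=C(C)C | intermediate
13 | trimethylammonium iodide from 12 and MeI (not isolated) | [I-].COC(=O)C[C@H](C(=C)CO[Si](c1ccccc1)(c1ccccc1)C(C)(C)C)C[C@H](C(=O)CC[N+](C)(C)C)CC=C(C)C | intermediate
14 | methyl (3R,5R)-5-acryloyl-8-methyl-3-[3-(TBDPS-oxy)prop-1-en-2-yl]non-7-enoate | COC(=O)C[C@H](C(=C)CO[Si](c1ccccc1)(c1ccccc1)C(C)(C)C)C[C@H](C(=O)C=C)CC=C(C)C | intermediate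
15 | methyl (3R,5R)-8-methyl-3-[3-(TBDPS-oxy)prop-1-en-2-yl]-5-(2-vinyl-1,3-dioxolan-2-yl)non-7-enoate | COC(=O)C[C@H](C(=C)CO[Si](c1ccccc1)(c1ccccc1)C(C)(C)C)C[C@H](C1(C=C)OCCO1)CC=C(C)C | intermediate
16 | (3R,5R)-8-methyl-3-[3-(TBDPS-oxy)prop-1-en-2-yl]-5-(2-vinyl-1,3-dioxolan-2-yl)non-7-en-1-ol | OCC[C@H](C(=C)CO[Si](c1ccccc1)(c1ccccc1)C(C)(C)C)C[C@H](C1(C=C)OCCO1)CC=C(C)C | intermediate
17 | (3R,5R)-1-iodo-8-methyl-3-[3-(TBDPS-oxy)prop-1-en-2-yl]-5-(2-vinyl-1,3-dioxolan-2-yl)non-7-ene | ICC[C@H](C(=C)CO[Si](c1ccccc1)(c1ccccc1)C(C)(C)C)C[C@H](C1(C=C)OCCO1)CC=C(C)C | intermediate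
18 | 2-methylcyclopent-2-en-1-one | CC1=CCCC1=O | starting material
19 | bromomagnesium (S)-2-methyl-3-vinylcyclopent-1-en-1-olate (not isolated) | C=C[C@@H]1CCC(O[Mg]Br)=C1C | intermediate
20 | (S)-trimethyl[(2-methyl-3-vinylcyclopent-1-en-1-yl)oxy]silane | C=C[C@@H]1CCC(O[Si](C)(C)C)=C1C | intermediate
21 | lithium (S)-2-methyl-3-vinylcyclopent-1-en-1-olate (not isolated) | [Li+].C=C[C@@H]1CCC([O-])=C1C | intermediate
22 | (2S,3S)-2-methyl-3-vinylcyclopentan-1-one carrying at C2 the nine-carbon chain of 17 (joined through its former CH2I carbon), chain trans to vinyl | C=C[C@@H]1CCC(=O)[C@@]1(C)CC[C@H](C(=C)CO[Si](c2ccccc2)(c2ccccc2)C(C)(C)C)C[C@H](C2(C=C)OCCO2)CC=C(C)C | intermediate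
23 | 22 with the prenyl alkene as a 3,3-dimethyloxirane (both epoxide epimers) | C=C[C@@H]1CCC(=O)[C@@]1(C)CC[C@H](C(=C)CO[Si](c2ccccc2)(c2ccccc2)C(C)(C)C)C[C@H](C2(C=C)OCCO2)CC2OC2(C)C | intermediate
24 | trans-fused bicyclo[8.3.0]tridecenone: cyclopentanone fused at C4–C7 to the ten-membered ring, C1 dioxolane, (Z)-C2=C3, C7 methyl, C10 3-(TBDPS-oxy)prop-1-en-2-yl, C12 (3,3-dimethyloxiran-2-yl)methyl | C13(OCCO3)/C=C\[C@@H]2CCC(=O)[C@@]2(C)CC[C@H](C(=C)CO[Si](c4ccccc4)(c4ccccc4)C(C)(C)C)C[C@H]1CC1OC1(C)C | intermediate
25 | as 24 but with the C12 prenyl group restored | C13(OCCO3)/C=C\[C@@H]2CCC(=O)[C@@]2(C)CC[C@H](C(=C)CO[Si](c4ccccc4)(c4ccccc4)C(C)(C)C)C[C@H]1CC=C(C)C | intermediate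
26 | lithium enolate of 25 towards C6 (not isolated) | [Li+].C13(OCCO3)/C=C\[C@@H]2CC=C([O-])[C@@]2(C)CC[C@H](C(=C)CO[Si](c4ccccc4)(c4ccccc4)C(C)(C)C)C[C@H]1CC=C(C)C | intermediate
27 | 25 with a trifluoroacetyl group on C6 (not isolated) | C13(OCCO3)/C=C\[C@@H]2CC(C(=O)C(F)(F)F)C(=O)[C@@]2(C)CC[C@H](C(=C)CO[Si](c4ccccc4)(c4ccccc4)C(C)(C)C)C[C@H]1CC=C(C)C | intermediate
28 | 25 with a diazo group on C6 (2-diazo ketone) | C13(OCCO3)/C=C\[C@@H]2CC(=[N+]=[N-])C(=O)[C@@]2(C)CC[C@H](C(=C)CO[Si](c4ccccc4)(c4ccccc4)C(C)(C)C)C[C@H]1CC=C(C)C | intermediate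
29 | ketene exocyclic at C6 of the trans-fused cyclobutane (not isolated) | C13(OCCO3)/C=C\[C@@H]2CC(=C=O)[C@@]2(C)CC[C@H](C(=C)CO[Si](c4ccccc4)(c4ccccc4)C(C)(C)C)C[C@H]1CC=C(C)C | intermediate
30 | C6 epimer of 31, ester trans to the C7 methyl group (not isolated) | C13(OCCO3)/C=C\[C@@H]2C[C@@H](C(=O)OC)[C@@]2(C)CC[C@H](C(=C)CO[Si](c4ccccc4)(c4ccccc4)C(C)(C)C)C[C@H]1CC=C(C)C | intermediate
31 | trans-fused bicyclo[8.2.0]dodecene: cyclobutane C4–C5–C6–C7 with CO2Me on C6 cis to the C7 methyl group, C1 dioxolane, (Z)-C2=C3, C10 and C12 branches as in 25 | C13(OCCO3)/C=C\[C@@H]2C[C@H](C(=O)OC)[C@@]2(C)CC[C@H](C(=C)CO[Si](c4ccccc4)(c4ccccc4)C(C)(C)C)C[C@H]1CC=C(C)C | intermediate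
32 | 31 with the ester as 1-methoxyvinyl group (not isolated) | C13(OCCO3)/C=C\[C@@H]2C[C@H](C(=C)OC)[C@@]2(C)CC[C@H](C(=C)CO[Si](c4ccccc4)(c4ccccc4)C(C)(C)C)C[C@H]1CC=C(C)C | intermediate
33 | C6 acetyl compound with C1 ketone conjugated to (Z)-C2=C3 | O=C1/C=C\[C@@H]2C[C@H](C(C)=O)[C@@]2(C)CC[C@H](C(=C)CO[Si](c3ccccc3)(c3ccccc3)C(C)(C)C)C[C@H]1CC=C(C)C | intermediate
34 | diketone: C6 acetyl, C1 ketone, C2 and C3 saturated | O=C1CC[C@@H]2C[C@H](C(C)=O)[C@@]2(C)CC[C@H](C(=C)CO[Si](c3ccccc3)(c3ccccc3)C(C)(C)C)C[C@H]1CC=C(C)C | intermediate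
35 | TBDPS ether of the target's allylic alcohol: C1 exo-methylene, C6 isopropenyl | C=C1CC[C@@H]2C[C@H](C(=C)C)[C@@]2(C)CC[C@H](C(=C)CO[Si](c3ccccc3)(c3ccccc3)C(C)(C)C)C[C@H]1CC=C(C)C | intermediate
36 | allylic alcohol (C10 branch 3-hydroxyprop-1-en-2-yl) | C=C1CC[C@@H]2C[C@H](C(=C)C)[C@@]2(C)CC[C@H](C(=C)CO)C[C@H]1CC=C(C)C | intermediate
37 | enal (C10 branch 3-oxoprop-1-en-2-yl) | C=C1CC[C@@H]2C[C@H](C(=C)C)[C@@]2(C)CC[C@H](C(=C)C=O)C[C@H]1CC=C(C)C | intermediate
38 | CNP0198062.1 | C=C1CC[C@@H]2C[C@H](C(=C)C)[C@@]2(C)CC[C@H](C(=C)C(=O)O)C[C@H]1CC=C(C)C | target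

**Step count and risks**

Total: 24 steps. Longest linear sequence: 23 steps, from (R)-carvone 1 to 38 (steps 1–11 and 13–24); step 12 is the one-step side branch from 18.

Steps most likely to fail:

1. Step 15 (ring-closing metathesis). The ten-membered ring closes slowly, so the ruthenium carbene may instead close onto the hindered 1,1-disubstituted alkene at C10 (a seven- or six-membered ring) or react between molecules to give dimers. The fallback removes that alkene from play as well. It sets out from 22: dimethyldioxirane (about 2.2 equiv, acetone, 0 °C) should epoxidise both the prenyl alkene and the 2-(silyloxymethyl)vinyl alkene, the two vinyl groups being the slowest, to give the bis-epoxide diene F1. Ring-closing metathesis under the conditions of step 15, now with the two vinyl groups as the only alkenes, should give the ring-closed bis-epoxide F2. Excess WCl6/n-BuLi, as in step 16, then removes both epoxide oxygens, and the route is rejoined at 25.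

2. Step 13 (enolate alkylation). SN2 attack of a tetrasubstituted enolate on an unactivated primary iodide is slow, so proton transfer between enolate and product may compete and lead to regioisomeric or doubly alkylated ketones. The fallback forms the C7–C8 bond by an aldol reaction instead. It sets out from 16 and 20: oxidation of 16 (Dess–Martin periodinane, NaHCO3, CH2Cl2) should give the chain aldehyde F3. The lithium enolate 21 (from 20 and MeLi) should add to F3 at −78 °C, again on the face opposite the vinyl group, to give the β-hydroxy ketone F4 as a mixture at the C8 carbinol. O-Phenyl chlorothionoformate with pyridine and DMAP should give the O-phenyl thionocarbonate F5, and Barton–McCombie reduction (Bu3SnH at high concentration, AIBN, toluene, 80 °C) removes the C8 oxygen. The route is rejoined at 22.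

3. Step 12 (asymmetric vinyl addition). Vinyl transfer may proceed partly through an uncatalysed or ligand-free pathway, which would erode the enantiomeric purity of C4. The fallback replaces asymmetric catalysis by resolution through the enantiopure iodide. It sets out from 18: ligand-free copper-catalysed addition (vinylMgBr, CuBr·SMe2 cat., TMSCl, HMPA, THF, −78 °C) should give the racemic silyl enol ether F6. MeLi releases the racemic lithium enolate F7, and alkylation with 17 as in step 13 should give 22 together with the ring-diastereomeric ketone F8, which has both ring centres inverted. The two are diastereomers because of the carvone-derived centres and should be separable by chromatography, so the route is rejoined at 22.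

**Further compounds**

F1 | step 15 | bis-epoxide of 22 (prenyl and C10 alkenyl groups as oxiranes, epoxide epimers) | C=C[C@@H]1CCC(=O)[C@@]1(C)CC[C@H](C2(CO[Si](c3ccccc3)(c3ccccc3)C(C)(C)C)CO2)C[C@H](C2(C=C)OCCO2)CC2OC2(C)C
F2 | step 15 | ring-closed bis-epoxide (as 24 with the C10 alkenyl group also epoxidised) | C13(OCCO3)/C=C\[C@@H]2CCC(=O)[C@@]2(C)CC[C@H](C4(CO[Si](c5ccccc5)(c5ccccc5)C(C)(C)C)CO4)C[C@H]1CC1OC1(C)C
F3 | step 13 | chain aldehyde from 16 | O=CC[C@H](C(=C)CO[Si](c1ccccc1)(c1ccccc1)C(C)(C)C)C[C@H](C1(C=C)OCCO1)CC=C(C)C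
F4 | step 13 | β-hydroxy ketone (22 with OH on C8, both C8 epimers) | C=C[C@@H]1CCC(=O)[C@@]1(C)C(O)C[C@H](C(=C)CO[Si](c2ccccc2)(c2ccccc2)C(C)(C)C)C[C@H](C2(C=C)OCCO2)CC=C(C)C
F5 | step 13 | O-phenyl thionocarbonate of F4 | C=C[C@@H]1CCC(=O)[C@@]1(C)C(OC(=S)Oc2ccccc2)C[C@H](C(=C)CO[Si](c2ccccc2)(c2ccccc2)C(C)(C)C)C[C@H](C2(C=C)OCCO2)CC=C(C)C
F6 | step 12 | racemic trimethyl[(2-methyl-3-vinylcyclopent-1-en-1-yl)oxy]silane | C=CC1CCC(O[Si](C)(C)C)=C1C
F7 | step 12 | racemic lithium 2-methyl-3-vinylcyclopent-1-en-1-olate | [Li+].C=CC1CCC([O-])=C1C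
F8 | step 12 | diastereomer of 22 with (2R,3R) ring centres | C=C[C@H]1CCC(=O)[C@]1(C)CC[C@H](C(=C)CO[Si](c2ccccc2)(c2ccccc2)C(C)(C)C)C[C@H](C2(C=C)OCCO2)CC=C(C)C
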